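**Plan**
- Germacrane numbering is used: carbocycle C1–C10 (C1 ketone, C3 carbinol, C8 tiglate, C9/C10 diol) and γ-lactone ring O–C6–C7–C11(=C13H2)–C12. The ten-membered ring C1–C10 holds only one alkene, the trisubstituted Z C4=C5 between carbinol C3 and lactone carbinol C6. One cut there leaves a C4 isopropenyl group and a C6 vinyl group.
- Retrosynthetic cuts, in order: C4=C5 (ring-closing metathesis); C5=CH2 and O6–C12 (vinyl group, lactone); O8–acyl (tiglate); C7–C8 (indium allylation); C2–C3 (boron aldol with methacrolein); C1–C2 (methyl ketone); C9=C10 (Z-olefination, then osmylation).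
- Forward: a C1–C4/C8–C10 aldehyde (eight steps) and a C5–C7/C11–C13 allylic bromide (two steps) are joined at C7–C8. The lactone ring closes after tiglation. The ten-membered ring closes in the penultimate step.
- Stereochemistry: C6 comes from (R)-glyceraldehyde acetonide. C9 and C10 come from osmylation of a Z-enoate steered by the stereocentre of (S)-glyceraldehyde acetonide, which is later cut down to the C8 aldehyde. C3 comes from (+)-Ipc2BCl. C7 and C8 are set in the allylation (Z-allylindium chair, Felkin–Anh face of the aldehyde, allyl face anti to C6–O). The alkene geometry is set by the ring.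

Key step: step 16

Assumption: both antipodes of glyceraldehyde acetonide are bought and distilled directly before use, because they oligomerise and slowly racemise on storage.

Step 1
Reactants: 1 (S)-glyceraldehyde acetonide (CHO = C9; ring CH = future C8; ring CH2 = extra carbon); 2 ethyl 2-[bis(2,2,2-trifluoroethoxy)phosphoryl]propanoate
Product: 4 ethyl (2Z)-3-[(4R)-2,2-dimethyl-1,3-dioxolan-4-yl]-2-methylprop-2-enoate, via potassium phosphonate carbanion 3 (not isolated)
Conditions: KN(SiMe3)2, 18-crown-6, THF, −78 °C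
Reagents that add atoms: none
Why: Still–Gennari variant of the Horner–Wadsworth–Emmons olefination, in which the electron-poor trifluoroethyl phosphonate with a dissociated potassium counter-ion collapses kinetically to the Z-trisubstituted enoate, placing the future C8 and C1 cis as the later cis-dioxolane requires while the cold, fast reaction leaves the α-alkoxy stereocentre intact.

Step 2
Reactants: 4 Z-enoate
Product: 5 ethyl (2S,3S)-3-[(4S)-2,2-dimethyl-1,3-dioxolan-4-yl]-2,3-dihydroxy-2-methylpropanoate (ethyl 4,5-O-isopropylidene-2-C-methyl-L-ribonate)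
Conditions: OsO4 (cat.), NMO, acetone–H2O, rt
Reagents that add atoms: N-methylmorpholine N-oxide C[N+]1([O-])CCOCC1; water O; OsO4 as oxygen carrier O=[Os](=O)(=O)=O
Why: Catalytic (Upjohn) dihydroxylation, in which suprafacial addition to the Z-alkene fixes the C9/C10 relationship and, with the allylic hydrogen held in the alkene plane by A(1,3) strain, OsO4 attacks anti to the allylic C–O bond so that O9 comes out erythro to the resident oxygen (9S,10S).

Step 3
Reactants: 5 diol ester
Product: 6 ethyl (4S,5S)-5-[(4S)-2,2-dimethyl-1,3-dioxolan-4-yl]-2,2,4-trimethyl-1,3-dioxolane-4-carboxylate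
Conditions: Me2C(OMe)2, CSA (cat.), CH2Cl2, rt
Reagents that add atoms: 2,2-dimethoxypropane COC(C)(C)OC
Why: Acid-catalysed transketalisation under anhydrous conditions, for which the C9,C10 dioxolane (C8 and C1 cis on the ring) is the only way to cap both remaining hydroxyls in a five-membered ring.

Step 4
Reactants: 6 bis-acetonide ester
Product: 7 (4S,5S)-5-[(4S)-2,2-dimethyl-1,3-dioxolan-4-yl]-N-methoxy-N,2,2,4-tetramethyl-1,3-dioxolane-4-carboxamide
Conditions: MeNH(OMe)·HCl, iPrMgCl, THF, −20 to 0 °C
Reagents that add atoms: N,O-dimethylhydroxylamine hydrochloride CNOC.Cl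
Why: Weinreb amide synthesis by aminolysis of the ester with the magnesium amide, a method that copes with hindered α-alkoxy esters and touches no stereocentre.

Step 5
Reactants: 7 Weinreb amide
Product: 8 1-{(4S,5S)-5-[(4S)-2,2-dimethyl-1,3-dioxolan-4-yl]-2,2,4-trimethyl-1,3-dioxolan-4-yl}ethan-1-one (C1 methyl ketone)
Conditions: MeMgBr, THF, 0 °C
Reagents that add atoms: methylmagnesium bromide C[Mg]Br
Why: Weinreb ketone synthesis, in which the chelated tetrahedral adduct persists until work-up so that exactly one methyl group (C2) is delivered.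

Step 6
Reactants: 8 methyl ketone; 9 methacrolein
Product: 12 (3S)-1-{(4S,5S)-5-[(4S)-2,2-dimethyl-1,3-dioxolan-4-yl]-2,2,4-trimethyl-1,3-dioxolan-4-yl}-3-hydroxy-4-methylpent-4-en-1-one, via enol diisopinocampheylborinate 10 (not isolated), via boron aldolate 11 (not isolated)
Conditions: (+)-Ipc2BCl, Et3N, Et2O, 0 °C; 9, −78 to −20 °C; MeOH, pH 7 buffer, 30% H2O2, 0 °C
Reagents that add atoms: none
Why: Boron-mediated aldol addition of a methyl ketone under reagent control, in which the kinetic enol borinate adds through a cyclic transition state whose (+)-Ipc ligands expose the Si face of methacrolein and so give the 3S carbinol, any 3R epimer being a separable diastereomer.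

Step 7
Reactants: 12 β-hydroxy ketone
Product: 13 (3S)-3-(tert-butyldimethylsilyloxy) derivative of 12
Conditions: TBSOTf, 2,6-lutidine, CH2Cl2, −78 °C
Reagents that add atoms: tert-butyldimethylsilyl triflate CC(C)(C)[Si](C)(C)OS(=O)(=O)C(F)(F)F
Why: O-silylation with a silyl triflate and a hindered base is fast at low temperature and thereby avoids retro-aldol cleavage or β-elimination of the β-hydroxy ketone.

Step 8
Reactants: 13 silyl ether
Product: 15 (4R,5S)-5-[(3S)-3-(tert-butyldimethylsilyloxy)-4-methylpent-4-enoyl]-2,2,5-trimethyl-1,3-dioxolane-4-carbaldehyde (C8 aldehyde), via terminal 1,2-diol 14 (not isolated)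
Conditions: H5IO6, EtOAc, 0 °C to rt
Reagents that add atoms: none
Why: One-pot selective hydrolysis of the less substituted terminal acetonide followed by Malaprade glycol cleavage, which turns the stereocentre that steered the osmylation into the C8 aldehyde carbon while the fully substituted, ketone-deactivated C9,C10 acetonide and the secondary silyl ether remain.

Step 9
Reactants: 16 (R)-glyceraldehyde acetonide (CHO = C7; ring CH = C6; ring CH2 = C5); 17 methyl acrylate
Product: 18 methyl 2-{[(4R)-2,2-dimethyl-1,3-dioxolan-4-yl](hydroxy)methyl}prop-2-enoate (both carbinol epimers)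
Conditions: DABCO, 1,4-dioxane–H2O, rt
Reagents that add atoms: none
Why: Morita–Baylis–Hillman reaction of an activated α-alkoxy aldehyde, whose new carbinol centre is irrelevant because the next step erases it, while C6 is carried in from the chiral pool.

Step 10
Reactants: 18 Baylis–Hillman alcohol
Product: 19 methyl (2Z)-2-(bromomethyl)-3-[(4S)-2,2-dimethyl-1,3-dioxolan-4-yl]prop-2-enoate
Conditions: NBS, Me2S, CH2Cl2, 0 °C to rt
Reagents that add atoms: N-bromosuccinimide O=C1CCC(=O)N1Br
Why: Allylic bromination with transposition (SN2′ attack of bromide on the alkoxysulfonium salt), which with Baylis–Hillman alcohols gives the more stable Z-2-(bromomethyl)enoate with C6 cis to CH2Br under acid-free conditions that spare the acetonide.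

Step 11
Reactants: 15 C8 aldehyde; 19 allylic bromide
Product: 21 C7–C8 coupled homoallylic alcohol (methyl ester; CIP 3S,6S,7R,8S,9S,10S; spatial arrangement as in the target), via allylindium dibromide 20 (not isolated)
Conditions: indium powder, THF–H2O, rt
Reagents that add atoms: none
Why: Barbier-type indium 2-(alkoxycarbonyl)allylation, chemoselective for the aldehyde over the hindered C1 ketone, in which the Z-allylindium bonds at C7 through a chair transition state (7,8-syn), the aldehyde is taken on its Felkin–Anh face anti to the C9–O bond (8,9-anti) and the allyl unit, held by A(1,3) strain with H6 in the alkene plane, reacts on the face anti to the C6–O bond, three preferences that converge on the C7 and C8 configuration of the target.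

Step 12
Reactants: 21 homoallylic alcohol; 22 tiglic acid
Product: 24 C8 tiglate (CIP 3S,6S,7S,8S,9S,10S), via tiglic 2,4,6-trichlorobenzoic anhydride 23 (not isolated)
Conditions: 2,4,6-Cl3C6H2COCl, Et3N, toluene, rt; 21, DMAP, rt to 40 °C
Reagents that add atoms: none
Why: Yamaguchi esterification, whose mixed anhydride–DMAP pair acylates hindered secondary alcohols without disturbing the E geometry of the tiglate, and although 21 may rest as a C1 hemiketal only its open hydroxy ketone tautomer offers an acylable secondary hydroxyl.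

Step 13
Reactants: 24 tiglate
Product: 26 trans-α-methylene-γ-butyrolactone bearing CH2OH (C5) at C6 (CIP 3S,6S,7S,8S,9S,10S), via 5,6-diol 25 (not isolated)
Conditions: PPTS (cat.), MeOH, 40 °C; concentrate; toluene, 60 °C
Reagents that add atoms: none
Why: Mild acid-catalysed transketalisation frees the terminal 5,6-diol selectively, and O6 then closes onto the acrylate ester (lactonisation, five-membered ring preferred over the six-membered ring through O5) with no change at C6 or C7, so the ring carries C5 and C8 trans.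

Step 14
Reactants: 26 primary alcohol
Product: 27 C5 aldehyde (CIP 3S,6S,7R,8S,9S,10S)
Conditions: Dess–Martin periodinane, CH2Cl2, 0 °C to rt
Reagents that add atoms: none
Why: Dess–Martin oxidation stops at the aldehyde and is neutral enough not to epimerise C6 or shift the exocyclic methylene.

Step 15
Reactants: 27 C5 aldehyde
Product: 28 seco C4,C5 diene (C6 vinyl; C4 isopropenyl; C3 OTBS; C9,C10 acetonide; C8 tiglate; CIP 3S,6R,7S,8S,9S,10S)
Conditions: CH2I2, Zn dust, Ti(OiPr)4, THF, rt
Reagents that add atoms: diiodomethane ICI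
Why: Non-basic methylenation with the gem-dizinc–titanium reagent (Takai–Lombardo type), which is known to prefer aldehydes over ketones and esters and therefore spares the hindered C1 ketone, the lactone, the tiglate and the configuration at C6.

Step 16
Reactants: 28 seco C4,C5 diene
Product: 30 protected target (ten-membered ring closed; Z C4=C5; C3 OTBS; C9,C10 acetonide), via C5 ruthenium alkylidene RuCl2(=CHR)(H2IMes) 29 (not isolated)
Conditions: second-generation Grubbs catalyst RuCl2(=CHPh)(PCy3)(H2IMes) (15 mol %, in portions), 1,4-benzoquinone (cat.), toluene, 0.5 mM, 80 °C, argon sparge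
Reagents that add atoms: none
Why: Olefin metathesis by the Chauvin mechanism: phosphine loss from the catalyst frees a coordination site, the carbene is handed to the only monosubstituted alkene (the C6 vinyl group) to give alkylidene 29, and 29 adds across the 1,1-disubstituted C4 alkene in a [2+2] sense and cycloreverts, which forms C4=C5 and a ruthenium methylidene that re-enters the cycle with release of ethene. The closest known reaction type is medium-ring RCM to trisubstituted cycloalkenes, documented for ten-membered carbocycles and lactones with allylic oxygen on both sides. One ring is closed, the ten-membered carbocycle C1–C10, by end-to-end union of the two terminal alkenes so that the new double bond is endocyclic, and sub-millimolar concentration with purging of ethene biases the system towards cyclisation over oligomers. No stereocentre is made, and the existing ones see neither acid nor base. The selectivity that matters most is alkene geometry: the trans-fused lactone at C6–C7 and the cis-fused dioxolane at C9–C10 fold the chain so that C3 and C6 meet on the same side, and an E trisubstituted alkene would add strain to this ring system, so the Z isomer should prevail. Site selectivity among the four alkenes rests on electronics and substitution, since the α-methylene lactone and the tiglate are electron-poor and hindered and could only close a four-membered ring or engage a trisubstituted enoate.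

Step 17
Reactants: 30 protected target
Product: 31 CNP0106709.2 (3S,6R,7S,8S,9S,10S; 4Z)
Conditions: TFA–H2O 9:1, CH2Cl2, 0 °C
Reagents that add atoms: none
Why: Acidic solvolysis removes the allylic silyl ether and the acetonide in one operation under conditions that the tiglate, the α-methylene lactone and the Z alkene tolerate.

**Compound list**
1 | (S)-glyceraldehyde acetonide; (4S)-2,2-dimethyl-1,3-dioxolane-4-carbaldehyde | O=C[C@@H]1COC(C)(C)O1 | starting material
2 | ethyl 2-[bis(2,2,2-trifluoroethoxy)phosphoryl]propanoate | CCOC(=O)C(C)P(=O)(OCC(F)(F)F)OCC(F)(F)F | starting material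
3 | potassium phosphonate carbanion of 2 | [K+].CCOC(=O)[C-](C)P(=O)(OCC(F)(F)F)OCC(F)(F)F | intermediate
4 | ethyl (2Z)-3-[(4R)-2,2-dimethyl-1,3-dioxolan-4-yl]-2-methylprop-2-enoate | CCOC(=O)/C(C)=C\[C@@H]1COC(C)(C)O1 | intermediate
5 | ethyl (2S,3S)-3-[(4S)-2,2-dimethyl-1,3-dioxolan-4-yl]-2,3-dihydroxy-2-methylpropanoate | CCOC(=O)[C@@](C)(O)[C@@H](O)[C@@H]1COC(C)(C)O1 | intermediate
6 | ethyl (4S,5S)-5-[(4S)-2,2-dimethyl-1,3-dioxolan-4-yl]-2,2,4-trimethyl-1,3-dioxolane-4-carboxylate | CCOC(=O)[C@@]1(C)OC(C)(C)O[C@H]1[C@@H]1COC(C)(C)O1 | intermediate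
7 | (4S,5S)-5-[(4S)-2,2-dimethyl-1,3-dioxolan-4-yl]-N-methoxy-N,2,2,4-tetramethyl-1,3-dioxolane-4-carboxamide | CON(C)C(=O)[C@@]1(C)OC(C)(C)O[C@H]1[C@@H]1COC(C)(C)O1 | intermediate
8 | 1-{(4S,5S)-5-[(4S)-2,2-dimethyl-1,3-dioxolan-4-yl]-2,2,4-trimethyl-1,3-dioxolan-4-yl}ethan-1-one | CC(=O)[C@@]1(C)OC(C)(C)O[C@H]1[C@@H]1COC(C)(C)O1 | intermediate
9 | methacrolein | C=C(C)C=O | starting material
10 | enol diisopinocampheylborinate of 8 (C1=C2H2; boron on O1; Ipc ligands from (−)-α-pinene) | C=C(OB([C@H]1C[C@H]2C[C@@H]([C@@H]1C)C2(C)C)[C@H]1C[C@H]2C[C@@H]([C@@H]1C)C2(C)C)[C@@]1(C)OC(C)(C)O[C@H]1[C@@H]1COC(C)(C)O1 | intermediate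
11 | boron aldolate of 12 (O3–B(Ipc)2) | C=C(C)[C@@H](OB([C@H]1C[C@H]2C[C@@H]([C@@H]1C)C2(C)C)[C@H]1C[C@H]2C[C@@H]([C@@H]1C)C2(C)C)CC(=O)[C@@]1(C)OC(C)(C)O[C@H]1[C@@H]1COC(C)(C)O1 | intermediate
12 | (3S)-1-{(4S,5S)-5-[(4S)-2,2-dimethyl-1,3-dioxolan-4-yl]-2,2,4-trimethyl-1,3-dioxolan-4-yl}-3-hydroxy-4-methylpent-4-en-1-one | C=C(C)[C@@H](O)CC(=O)[C@@]1(C)OC(C)(C)O[C@H]1[C@@H]1COC(C)(C)O1 | intermediate
13 | (3S)-3-(tert-butyldimethylsilyloxy) ether of 12 | C=C(C)[C@@H](O[Si](C)(C)C(C)(C)C)CC(=O)[C@@]1(C)OC(C)(C)O[C@H]1[C@@H]1COC(C)(C)O1 | intermediate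
14 | terminal 1,2-diol; (3S)-3-(tert-butyldimethylsilyloxy)-1-{(4S,5S)-5-[(1S)-1,2-dihydroxyethyl]-2,2,4-trimethyl-1,3-dioxolan-4-yl}-4-methylpent-4-en-1-one | C=C(C)[C@@H](O[Si](C)(C)C(C)(C)C)CC(=O)[C@@]1(C)OC(C)(C)O[C@H]1[C@@H](O)CO | intermediate
15 | (4R,5S)-5-[(3S)-3-(tert-butyldimethylsilyloxy)-4-methylpent-4-enoyl]-2,2,5-trimethyl-1,3-dioxolane-4-carbaldehyde | C=C(C)[C@@H](O[Si](C)(C)C(C)(C)C)CC(=O)[C@@]1(C)OC(C)(C)O[C@H]1C=O | intermediate
16 | (R)-glyceraldehyde acetonide; (4R)-2,2-dimethyl-1,3-dioxolane-4-carbaldehyde | O=C[C@H]1COC(C)(C)O1 | starting material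
17 | methyl acrylate | C=CC(=O)OC | starting material
18 | methyl 2-{[(4R)-2,2-dimethyl-1,3-dioxolan-4-yl](hydroxy)methyl}prop-2-enoate (carbinol epimers) | C=C(C(=O)OC)C(O)[C@H]1COC(C)(C)O1 | intermediate
19 | methyl (2Z)-2-(bromomethyl)-3-[(4S)-2,2-dimethyl-1,3-dioxolan-4-yl]prop-2-enoate | COC(=O)/C(CBr)=C/[C@H]1COC(C)(C)O1 | intermediate
20 | allylindium dibromide from 19 (indium on C13; alkene geometry kept) | COC(=O)/C(C[In](Br)Br)=C/[C@H]1COC(C)(C)O1 | intermediate
21 | homoallylic alcohol: C7 carries the C11(=C13H2)–CO2Me acrylate, the (4S)-dioxolane (C5,C6) and the C8 carbinol; C3 OTBS; C9,C10 acetonide (3S,6S,7R,8S,9S,10S) | C=C(C)[C@@H](O[Si](C)(C)C(C)(C)C)CC(=O)[C@@]1(C)OC(C)(C)O[C@H]1[C@@H](O)[C@@H](C(=C)C(=O)OC)[C@H]1COC(C)(C)O1 | intermediate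
22 | tiglic acid; (E)-2-methylbut-2-enoic acid | C/C=C(\C)C(=O)O | starting material
23 | tiglic 2,4,6-trichlorobenzoic anhydride | C/C=C(\C)C(=O)OC(=O)c1c(Cl)cc(Cl)cc1Cl | intermediate
24 | C8 tiglate of 21 (3S,6S,7S,8S,9S,10S) | C=C(C)[C@@H](O[Si](C)(C)C(C)(C)C)CC(=O)[C@@]1(C)OC(C)(C)O[C@H]1[C@@H](OC(=O)/C(C)=C/C)[C@@H](C(=C)C(=O)OC)[C@H]1COC(C)(C)O1 | intermediate
25 | 5,6-diol of 24 (methyl ester still open) | C=C(C)[C@@H](O[Si](C)(C)C(C)(C)C)CC(=O)[C@@]1(C)OC(C)(C)O[C@H]1[C@@H](OC(=O)/C(C)=C/C)[C@@H](C(=C)C(=O)OC)[C@H](O)CO | intermediate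
26 | trans-α-methylene-γ-butyrolactone with CH2OH at C6; C8 tiglate; C3 OTBS; C9,C10 acetonide (3S,6S,7S,8S,9S,10S) | C=C(C)[C@@H](O[Si](C)(C)C(C)(C)C)CC(=O)[C@@]3(C)OC(C)(C)O[C@H]3[C@@H](OC(=O)/C(C)=C/C)[C@H]1C(=C)C(=O)O[C@@H]1CO | intermediate
27 | C5 aldehyde of 26 (3S,6S,7R,8S,9S,10S) | C=C(C)[C@@H](O[Si](C)(C)C(C)(C)C)CC(=O)[C@@]3(C)OC(C)(C)O[C@H]3[C@@H](OC(=O)/C(C)=C/C)[C@H]1C(=C)C(=O)O[C@@H]1C=O | intermediate
28 | seco C4,C5 diene: C6 vinyl lactone, C4 isopropenyl, C3 OTBS, C9,C10 acetonide, C8 tiglate (3S,6R,7S,8S,9S,10S) | C=C(C)[C@@H](O[Si](C)(C)C(C)(C)C)CC(=O)[C@@]3(C)OC(C)(C)O[C@H]3[C@@H](OC(=O)/C(C)=C/C)[C@H]1C(=C)C(=O)O[C@@H]1C=C | intermediate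
29 | C5 ruthenium alkylidene RuCl2(=CHR)(H2IMes), R = C6 of the seco chain | C=C(C)[C@@H](O[Si](C)(C)C(C)(C)C)CC(=O)[C@@]3(C)OC(C)(C)O[C@H]3[C@@H](OC(=O)/C(C)=C/C)[C@H]1C(=C)C(=O)O[C@@H]1C=[Ru](Cl)(Cl)=C1N(c2c(C)cc(C)cc2C)CCN1c1c(C)cc(C)cc1C | intermediate
30 | protected target: ten-membered ring with Z C4=C5; C3 OTBS; C9,C10 acetonide (3S,6R,7S,8S,9S,10S) | C=C1C(=O)O[C@@H]2/C=C(/C)[C@@H](O[Si](C)(C)C(C)(C)C)CC(=O)[C@@]3(C)OC(C)(C)O[C@H]3[C@@H](OC(=O)/C(C)=C/C)[C@@H]12 | intermediate
31 | CNP0106709.2; (3S,6R,7S,8S,9S,10S,4Z)-3,9,10-trihydroxy-1-oxo-8-tigloyloxygermacra-4,11(13)-dien-12,6-olide | C=C1C(=O)O[C@@H]2/C=C(/C)[C@@H](O)CC(=O)[C@@](C)(O)[C@@H](O)[C@@H](OC(=O)/C(C)=C/C)[C@@H]12 | target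

**Counts**
Total step count: 17.
Longest linear sequence: 15 steps (from 1 through steps 1–8 and 11–17).

**Steps most likely to fail**

Step 16. The hindered 1,1-disubstituted C4 alkene next to the bulky silyl ether may fail to enter the ruthenacycle. Intermolecular metathesis at the C6 vinyl group, alkene migration by ruthenium hydrides or closure with the wrong geometry would then take over.
- The fallback sets out from 28. HF·pyridine in THF removes the silyl group to give the C3-hydroxy seco-diene F1.
- A free allylic hydroxyl is smaller than the silyl ether. It is also known to accelerate metathesis of the adjacent alkene by hydrogen bonding to a chloride ligand on ruthenium.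
- Ring closure of F1 with the same catalyst should therefore give the ring-closed C3 alcohol acetonide F2.
- Aqueous trifluoroacetic acid then removes the acetonide, and the route is rejoined at 31.

Step 11. Coordination of the dioxolane oxygen to indium could reverse the face of the allyl unit, and geometric equilibration of the allylindium could erode the syn preference. Lactonisation onto O8 could also consume the product.
- The fallback sets out from 18, which is acetylated (Ac2O, pyridine) to the Baylis–Hillman acetate F3.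
- Pd2(dba)3-catalysed borylation with B2pin2 proceeds with allylic transposition and gives the geometrically defined E-allylboronate F4, with C6 cis to the CH2B group.
- Thermal allylboration of 15 in toluene runs through a closed chair in which boron has no free site for the dioxolane oxygen. The syn relationship then follows from the alkene geometry alone.
- Hydrolytic work-up returns the route at 21.

Step 6. Facial selectivity may be poor, because the innate 1,5-anti bias of a boron enolate with a β-alkoxy group at C9 opposes the reagent.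
- The fallback sets out from 7, which iBu2AlH reduces to the C1 aldehyde F5.
- The lithium enolate of 3-methylbut-3-en-2-one (LiN(iPr)2, THF, −78 °C) adds to give the β-hydroxy enone F6, whose C1 epimers are of no consequence.
- Reduction with the (R)-Me-CBS oxazaborolidine and BH3·SMe2 sets C3 under catalyst control, with the isopropenyl group as the large substituent, and gives the 3S 1,3-diol F7.
- TBSCl and imidazole silylate the less hindered allylic hydroxyl to give the C3 silyl ether C1 carbinol F8.
- Dess–Martin oxidation of the neopentyl-type C1 carbinol rejoins the route at 13.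

Further compounds
F1 | step 16 | C3-hydroxy seco-diene (28 without the silyl group) | C=C(C)[C@@H](O)CC(=O)[C@@]3(C)OC(C)(C)O[C@H]3[C@@H](OC(=O)/C(C)=C/C)[C@H]1C(=C)C(=O)O[C@@H]1C=C
F2 | step 16 | ring-closed C3 alcohol acetonide (Z C4=C5) | C=C1C(=O)O[C@@H]2/C=C(/C)[C@@H](O)CC(=O)[C@@]3(C)OC(C)(C)O[C@H]3[C@@H](OC(=O)/C(C)=C/C)[C@@H]12
F3 | step 11 | Baylis–Hillman acetate; methyl 2-{acetoxy[(4R)-2,2-dimethyl-1,3-dioxolan-4-yl]methyl}prop-2-enoate | C=C(C(=O)OC)C(OC(C)=O)[C@H]1COC(C)(C)O1
F4 | step 11 | E-allylboronate; methyl (2E)-3-[(4S)-2,2-dimethyl-1,3-dioxolan-4-yl]-2-[(4,4,5,5-tetramethyl-1,3,2-dioxaborolan-2-yl)methyl]prop-2-enoate | COC(=O)/C(CB1OC(C)(C)C(C)(C)O1)=C/[C@H]1COC(C)(C)O1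
F5 | step 6 | C1 aldehyde; (4S,5S)-5-[(4S)-2,2-dimethyl-1,3-dioxolan-4-yl]-2,2,4-trimethyl-1,3-dioxolane-4-carbaldehyde | O=C[C@@]1(C)OC(C)(C)O[C@H]1[C@@H]1COC(C)(C)O1
F6 | step 6 | β-hydroxy enone (C1 carbinol epimers; C3 ketone) | C=C(C)C(=O)CC(O)[C@@]1(C)OC(C)(C)O[C@H]1[C@@H]1COC(C)(C)O1
F7 | step 6 | 3S 1,3-diol (C1 carbinol epimers) | C=C(C)[C@@H](O)CC(O)[C@@]1(C)OC(C)(C)O[C@H]1[C@@H]1COC(C)(C)O1
F8 | step 6 | C3 silyl ether C1 carbinol | C=C(C)[C@@H](O[Si](C)(C)C(C)(C)C)CC(O)[C@@]1(C)OC(C)(C)O[C@H]1[C@@H]1COC(C)(C)O1
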